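**Retrosynthetic overview**
- Helilupolone ⇒ 2',4',6'-trihydroxydihydrochalcone + three prenyl bromides. All three C-prenylations run in one pot, and the third hits an already prenylated carbon and dearomatises the ring (last step).
- Triol ⇒ its tri-O-methyl ether (BBr3 cleavage), so the metal-mediated steps meet no acidic OH.
- Key cut, ArCO-CH2-CH2 | Ph: ketone homoenolate (β-carbanion, reversed-polarity d3 synthon) + bromobenzene. The ketone β-carbon and the C–Br carbon are both acceptor sites, and they are joined through a palladium homoenolate.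
- The homoenolate is stored as 1-(2,4,6-trimethoxyphenyl)cyclopropan-1-ol ⇒ lithium enolate of 2',4',6'-trimethoxyacetophenone + CH2 (from CH2I2/SmI2).
- Rings: both six-membered rings are bought. The only ring made is the cyclopropane (step 1), and it is opened again in step 2.

Assumption: the target has no stereocentre (the quaternary ring carbon carries two identical prenyl groups), so it is achiral and there is no enantiomer to select; the given SMILES is one of several rapidly interconverting enol tautomers and is the one listed.

**Step 1**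
Reactants: 1 1-(2,4,6-trimethoxyphenyl)ethan-1-one; 2 diiodomethane
Product: 4 1-(2,4,6-trimethoxyphenyl)cyclopropan-1-ol, via lithium enolate 3 (not isolated)
Conditions: LiN(iPr)2 (1.1 equiv), THF, −78 °C; then CH2I2 (2 equiv), SmI2 (4.4 equiv), THF, −78 °C to rt; H2O
Reagents that add atoms: diiodomethane (2), ICI
Why: LiN(iPr)2 can only enolise the acetyl CH3, and the electron-rich C=C of 3 is methylenated by the carbenoid ICH2SmI2 (from CH2I2 and two SmI2) held on the enolate oxygen, a Simmons–Smith-type cyclopropanation of a lithium enolate that gives the cyclopropanol directly and creates no stereocentre.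

**Step 2 (key step)**
Reactants: 4 1-(2,4,6-trimethoxyphenyl)cyclopropan-1-ol; 5 bromobenzene
Product: 7 3-phenyl-1-(2,4,6-trimethoxyphenyl)propan-1-one, via phenylpalladium homoenolate 6 (not isolated)
Conditions: PhBr (1.5 equiv), Pd(OAc)2 (5 mol %), XPhos (10 mol %), Cs2CO3 (2 equiv), toluene, 80 °C
Reagents that add atoms: bromobenzene (5), Brc1ccccc1
Why: PhBr adds oxidatively to zerovalent palladium, Cs2CO3 places the cyclopropoxide of 4 on the metal, and strain-driven β-carbon elimination gives the divalent palladium homoenolate 6, in which the ketone β-carbon (normally an acceptor site) acts as the carbon donor and reductively eliminates onto the former C–Br carbon (palladium-catalysed cyclopropanol ring-opening cross-coupling, homoenolate arylation), with bulky XPhos making this faster than β-hydride elimination and no stereocentre being formed.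

**Step 3**
Reactants: 7 3-phenyl-1-(2,4,6-trimethoxyphenyl)propan-1-one
Product: 8 3-phenyl-1-(2,4,6-trihydroxyphenyl)propan-1-one
Conditions: BBr3 (6 equiv), CH2Cl2, −78 °C to rt, 16 h; then H2O
Reagents that add atoms: none
Why: Each aryl methyl ether binds BBr3 and loses its methyl group to bromide by SN2 (BBr3 ether cleavage, the two ortho ethers helped by chelation to the ketone), hydrolysis of the aryl borates frees the triol, and the ketone, the CH2CH2 chain and the phenyl ring are inert.

**Step 4**
Reactants: 8 3-phenyl-1-(2,4,6-trihydroxyphenyl)propan-1-one; 9 1-bromo-3-methylbut-2-ene (prenyl bromide)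
Product: 12 helilupolone, via monoprenyl ketone 10 (not isolated), via diprenyl ketone 11 (not isolated)
Conditions: prenyl bromide (3.3 equiv), liquid NH3/Et2O, −78 to −33 °C; NH3 evaporated, 1 M HCl
Reagents that add atoms: prenyl bromide (9), CC(C)=CCBr
Why: In liquid ammonia the ammonium phenoxide of the acylphloroglucinol attacks the soft allylic bromide through carbon by SN2, filling C3 (10) and C5 (11), and the third prenylation at an already prenylated carbon dearomatises the ring to the strongly stabilised enolised β-triketone (alkylative dearomatisation, the classical hop β-acid synthesis), the new quaternary carbon bearing two identical prenyl groups so that no stereocentre arises.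

**Compound list**
1 | 1-(2,4,6-trimethoxyphenyl)ethan-1-one (2',4',6'-trimethoxyacetophenone) | CC(=O)c1c(OC)cc(OC)cc1OC | starting material
2 | diiodomethane | ICI | starting material
3 | lithium 1-(2,4,6-trimethoxyphenyl)ethen-1-olate | [Li]OC(=C)c1c(OC)cc(OC)cc1OC | intermediate
4 | 1-(2,4,6-trimethoxyphenyl)cyclopropan-1-ol | COc1cc(OC)c(C2(O)CC2)c(OC)c1 | intermediate
5 | bromobenzene | Brc1ccccc1 | starting material
6 | phenyl[3-oxo-3-(2,4,6-trimethoxyphenyl)propyl]palladium (XPhos on Pd not drawn) | COc1cc(OC)c(C(=O)CC[Pd]c2ccccc2)c(OC)c1 | intermediate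
7 | 3-phenyl-1-(2,4,6-trimethoxyphenyl)propan-1-one | COc1cc(OC)c(C(=O)CCc2ccccc2)c(OC)c1 | intermediate
8 | 3-phenyl-1-(2,4,6-trihydroxyphenyl)propan-1-one (2',4',6'-trihydroxydihydrochalcone) | O=C(CCc1ccccc1)c1c(O)cc(O)cc1O | intermediate
9 | 1-bromo-3-methylbut-2-ene (prenyl bromide) | CC(C)=CCBr | starting material
10 | 3-phenyl-1-[2,4,6-trihydroxy-3-(3-methylbut-2-en-1-yl)phenyl]propan-1-one | CC(C)=CCc1c(O)cc(O)c(C(=O)CCc2ccccc2)c1O | intermediate
11 | 3-phenyl-1-[2,4,6-trihydroxy-3,5-bis(3-methylbut-2-en-1-yl)phenyl]propan-1-one | CC(C)=CCc1c(O)c(CC=C(C)C)c(O)c(C(=O)CCc2ccccc2)c1O | intermediate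
12 | helilupolone, 3,5-dihydroxy-4,6,6-tris(3-methylbut-2-en-1-yl)-2-(3-phenylpropanoyl)cyclohexa-2,4-dien-1-one (achiral) | CC(C)=CCC1=C(O)C(CC=C(C)C)(CC=C(C)C)C(=O)C(C(=O)CCc2ccccc2)=C1O | target

**Totals**
Total step count: 4. Longest linear sequence: 4.

**Steps most likely to fail, with fallbacks**

Step 2 is most at risk. Intermediate 6 can lose a β-hydride to give the enone, or 4 can simply be protonated open to the propiophenone. The fallback sets out from 4 and comes back at 7. It makes the β-hydride elimination the wanted reaction: Pd(OAc)2 (10 mol %), pyridine, O2 (1 atm), toluene, 80 °C turns 4 into the aryl vinyl ketone 1-(2,4,6-trimethoxyphenyl)prop-2-en-1-one F1. Phenyl is then brought in as the donor by rhodium-catalysed 1,4-addition of phenylboronic acid ([Rh(cod)Cl]2, KOH, dioxane/H2O, 50 °C, Hayashi–Miyaura addition), which gives 7.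

Step 4 comes second. O-prenylation, stalling at 11, a fourth prenylation and acid-induced chroman formation all erode the yield. The fallback sets out from 8 and comes back at 12. The triple C-alkylation is done with a π-allylpalladium electrophile instead (allyl methyl carbonate 3.3 equiv, Pd(PPh3)4 5 mol %, THF, rt; Tsuji–Trost allylation, the third one dearomatising). This gives 3,5-dihydroxy-2-(3-phenylpropanoyl)-4,6,6-tri(prop-2-en-1-yl)cyclohexa-2,4-dien-1-one F2. The three allyl groups are then converted into prenyl groups by cross-metathesis with 2-methylbut-2-ene (as solvent) and second-generation Grubbs catalyst at 40 °C, which gives 12.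

Step 1 comes third. The twisted, di-ortho-substituted enolate may be methylenated slowly, and the samarium carbenoid is short-lived. The fallback sets out from 1 and comes back at 4. The enol is trapped as a neutral, isolable species (TMSOTf, Et3N, CH2Cl2, 0 °C) to give the silyl enol ether trimethyl{[1-(2,4,6-trimethoxyphenyl)ethenyl]oxy}silane F3. This is cyclopropanated with a zinc carbenoid (Et2Zn, CH2I2, CH2Cl2, 0 °C, Furukawa variant of the Simmons–Smith reaction) to give trimethyl{[1-(2,4,6-trimethoxyphenyl)cyclopropyl]oxy}silane F4. Methanolysis (K2CO3 cat., MeOH, 0 °C) then frees 4.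

**Further compounds**
F1 | step 2 | 1-(2,4,6-trimethoxyphenyl)prop-2-en-1-one | C=CC(=O)c1c(OC)cc(OC)cc1OC
F2 | step 4 | 3,5-dihydroxy-2-(3-phenylpropanoyl)-4,6,6-tri(prop-2-en-1-yl)cyclohexa-2,4-dien-1-one | C=CCC1=C(O)C(CC=C)(CC=C)C(=O)C(C(=O)CCc2ccccc2)=C1O
F3 | step 1 | trimethyl{[1-(2,4,6-trimethoxyphenyl)ethenyl]oxy}silane | C=C(O[Si](C)(C)C)c1c(OC)cc(OC)cc1OC
F4 | step 1 | trimethyl{[1-(2,4,6-trimethoxyphenyl)cyclopropyl]oxy}silane | COc1cc(OC)c(C2(O[Si](C)(C)C)CC2)c(OC)c1
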